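**Strategy**

Numbering and enabling feature: ring C1 (C=O), C2=C3, C4 (CHOH), C5 (C(OH)R), C6 (CH2); chain C1'–C17'. In the single six-membered carbocycle, O1 and O4 stand 1,4 across C2=C3, O4 lies on the same face as the C5 hydroxyl, and C6 is a bare CH2. This is the pattern left when base isomerises a 2,3-dioxabicyclo[2.2.2]oct-5-ene bridged C1–O–O–C4.
Cuts: C1–O and C4–O are cut together (one O2), giving the arene hydrate (S)-1-alkenylcyclohexa-2,4-dien-1-ol. Its diene is traced through a dienyl triflate to an (S)-4-hydroxycyclohex-2-enone, then to a prochiral p-quinol (C5–O, from water) and a 4-alkenylphenol. Last, the aryl–C1' and C11'–C12' bonds are cut.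
Forward: the C6 and C11 chain pieces are joined first by Cu-catalysed Grignard coupling. The C17 chain is then fixed to 4-iodophenol by hydroboration and B-alkyl Suzuki–Miyaura coupling, and the benzene ring is reshaped into the carbocycle. No lasting ring is built; only the transient peroxide bridge forms.
Stereochemistry: C5 comes from ene-reductase desymmetrisation of the p-quinol. C4 comes from attack of singlet oxygen on the hydroxyl-bearing face of the dienol. The E-alkene is bought in with (E)-hex-3-en-1-ol.

Key step: step 10

Assumption: the sense of the enzymatic desymmetrisation cannot be predicted for a lipid-tailed quinol, so it is assumed that a panel of enantiocomplementary Old Yellow Enzyme homologues (OYE1, OYE2, OYE3, OPR1, OPR3, YqjM) contains a member that leaves the (S)-enone.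

**Route**

Step 1
Reactants: 1 (E)-hex-3-en-1-ol
Product: 2 (E)-1-bromohex-3-ene
Conditions: PPh3, NBS, CH2Cl2, −20 → 0 °C; pentane trituration, distillation
Reagents that add atoms: N-bromosuccinimide, O=C1CCC(=O)N1Br
Why: Appel-type bromination, in which the PPh3/NBS adduct activates the alcohol as an alkoxyphosphonium salt and bromide displaces Ph3PO by SN2 at the primary carbon without touching the E-alkene, the NBS variant being chosen because its by-products are involatile whereas the bromoform of the CBr4 variant would co-distil with 2 and disturb the Grignard formation that follows.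

Step 2
Reactants: 2 (E)-1-bromohex-3-ene; 3 11-bromoundec-1-ene
Product: 5 (E)-heptadeca-1,14-diene, via hexenylmagnesium bromide 4 (not isolated)
Conditions: 2, Mg, THF, 25–35 °C; then 3, Li2CuCl4 (cat.), THF, −10 °C → rt
Reagents that add atoms: none
Why: Copper-catalysed alkyl–alkyl cross-coupling of a Grignard reagent with a primary bromide (Kochi-type coupling with Li2CuCl4) should form the C11'–C12' bond by SN2-like attack of the alkylcuprate on 3 while both alkenes stay inert, and 4 is made near room temperature and used at once so that the slow homoallyl–cyclopropylcarbinyl exchange of such reagents cannot erode the E geometry.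

Step 3
Reactants: 5 (E)-heptadeca-1,14-diene; 6 4-iodophenol
Product: 8 4-[(E)-heptadec-14-enyl]phenol, via B-alkyl-9-BBN 7 (not isolated)
Conditions: 9-BBN (1.0 equiv), THF, 0 °C → rt; then 6, PdCl2(dppf) (cat.), aq. NaOH, THF, 60 °C; aq. NH4Cl work-up
Reagents that add atoms: none
Why: 9-BBN hydroborates the monosubstituted alkene in the anti-Markovnikov sense much faster than the internal 1,2-disubstituted one, and the hydroxyborate of 7 then hands its primary alkyl group to the arylpalladium iodide formed from 6 in a B-alkyl Suzuki–Miyaura coupling, in which dppf suppresses beta-hydride elimination and an extra equivalent of NaOH accommodates the acidic phenol.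

Step 4
Reactants: 8 4-[(E)-heptadec-14-enyl]phenol
Product: 9 4-[(E)-heptadec-14-enyl]-4-hydroxycyclohexa-2,5-dien-1-one (achiral p-quinol)
Conditions: PhI(OAc)2, aq. MeCN/acetone, 0 °C
Reagents that add atoms: water, O
Why: Oxidative dearomatisation of a 4-alkylphenol with a trivalent iodine reagent, in which the phenol oxygen binds to iodine, departure of PhI makes the ring electrophilic and water adds at the alkyl-bearing para carbon to give the p-quinol, the isolated chain alkene not being attacked by PhI(OAc)2 in the absence of acid activation.

Step 5
Reactants: 9 4-[(E)-heptadec-14-enyl]-4-hydroxycyclohexa-2,5-dien-1-one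
Product: 10 (S)-4-[(E)-heptadec-14-enyl]-4-hydroxycyclohex-2-en-1-one
Conditions: ene-reductase (Old Yellow Enzyme family, panel hit for the S product), NADP+ (cat.), glucose dehydrogenase, D-glucose, KH2PO4/K2HPO4 buffer pH 7, DMSO cosolvent, 30 °C
Reagents that add atoms: none
Why: Ene-reductase desymmetrisation of a 4,4-disubstituted cyclohexa-2,5-dienone, in which the bound substrate presents only one of its two enantiotopic C=C bonds to the reduced flavin, hydride goes to the beta carbon and an active-site proton to the alpha carbon, so that the prochiral carbinol carbon (C5 of the target) becomes the (S) stereocentre, while the hindered 4,4-disubstituted enone product should be reduced further only slowly.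

Step 6
Reactants: 10 (S)-4-[(E)-heptadec-14-enyl]-4-hydroxycyclohex-2-en-1-one
Product: 11 (S)-4-[(E)-heptadec-14-enyl]-4-(triethylsilyloxy)cyclohex-2-en-1-one
Conditions: Et3SiOTf, 2,6-lutidine, CH2Cl2, −78 → 0 °C
Reagents that add atoms: triethylsilyl trifluoromethanesulfonate, CC[Si](CC)(CC)OS(=O)(=O)C(F)(F)F
Why: Silylation of a hindered tertiary alcohol with a silyl triflate and a non-nucleophilic pyridine base is standard, the triethylsilyl group masks the acidic OH for the coming enolisation yet stays removable by fluoride without acid, and the stereocentre is not involved.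

Step 7
Reactants: 11 (S)-4-[(E)-heptadec-14-enyl]-4-(triethylsilyloxy)cyclohex-2-en-1-one
Product: 13 (S)-4-[(E)-heptadec-14-enyl]-4-(triethylsilyloxy)cyclohexa-1,5-dien-1-yl trifluoromethanesulfonate, via lithium dienolate 12 (not isolated)
Conditions: LDA, THF, −78 °C; then PhNTf2, −78 → 0 °C
Reagents that add atoms: N-phenylbis(trifluoromethanesulfonimide), O=S(=O)(N(c1ccccc1)S(=O)(=O)C(F)(F)F)C(F)(F)F
Why: Because the gamma carbon (C5 of the target) carries no hydrogen, LDA can only remove an alpha-prime proton and gives the cross-conjugated dienolate 12, whose O-sulfonylation with PhNTf2 (standard enol triflate synthesis) fixes the 1,3-diene skeleton without touching the stereocentre.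

Step 8
Reactants: 13 (S)-4-[(E)-heptadec-14-enyl]-4-(triethylsilyloxy)cyclohexa-1,5-dien-1-yl trifluoromethanesulfonate
Product: 14 (S)-triethyl({1-[(E)-heptadec-14-enyl]cyclohexa-2,4-dien-1-yl}oxy)silane
Conditions: Pd(OAc)2 (cat.), PPh3, HCO2H, Et3N (excess), DMF, 40 °C
Reagents that add atoms: none
Why: Palladium-catalysed formate hydrogenolysis of an enol triflate, in which zerovalent palladium inserts into the C–OTf bond, formate replaces triflate and loses CO2, and reductive elimination from the dienylpalladium hydride installs C–H with the diene position retained, the excess amine keeping the medium basic so that the acid-labile dienylic silyl ether is not ionised.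

Step 9
Reactants: 14 (S)-triethyl({1-[(E)-heptadec-14-enyl]cyclohexa-2,4-dien-1-yl}oxy)silane
Product: 15 (S)-1-[(E)-heptadec-14-enyl]cyclohexa-2,4-dien-1-ol (arene hydrate)
Conditions: Bu4NF, THF, 0 °C; aq. NaHCO3 work-up, Et3N-deactivated silica, used at once
Reagents that add atoms: none
Why: Fluoride-induced Si–O cleavage, driven by the strong Si–F bond, runs under basic conditions that arene hydrates tolerate, so the tertiary dienol should be released with its stereocentre intact provided work-up and chromatography are kept free of acid, which would trigger aromatising dehydration.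

Step 10
Reactants: 15 (S)-1-[(E)-heptadec-14-enyl]cyclohexa-2,4-dien-1-ol
Product: 17 (4R,5S)-5-[(E)-heptadec-14-enyl]-4,5-dihydroxycyclohex-2-en-1-one, via endoperoxide 16 (not isolated)
Conditions: O2, tetraphenylporphyrin (cat.), visible light, CH2Cl2 (filtered through basic Al2O3), −78 °C; then Et3N, −78 → 0 °C
Reagents that add atoms: dioxygen, O=O
Why: Dye-sensitised singlet oxygen engages the ring-held cisoid diene of 15 in a concerted suprafacial [4+2] cycloaddition that bonds one oxygen to the diene terminus beside the carbinol carbon (C4) and the other to the terminus beside the CH2 (C1), so the only ring closed is the transient 1,2-dioxine ring of the 2,3-dioxabicyclo[2.2.2]oct-5-ene 16, made by intermolecular cycloaddition, and no ring of the target is formed. Triethylamine then abstracts the C1 bridgehead hydrogen while the O–O bond breaks in an E2-like Kornblum–DeLaMare rearrangement that gives the C1 ketone, keeps C2=C3 and frees O4 as the alkoxide and then the hydroxyl, the closest known reaction type being photooxygenation of cyclohexa-1,3-dienes followed by amine-induced isomerisation to 4-hydroxycyclohex-2-enones. The new stereocentre C4 is decided by the diene face that oxygen attacks (the centre created at C1 is erased on opening): in non-polar CH2Cl2 the C5 hydroxyl can hydrogen-bond to the incoming oxygen while the larger alkyl chain covers the opposite face, so both effects place the bridge syn to the OH and lead to the cis-4,5-diol, (4R) from (5S). Site selectivity in the opening is also required and should follow from the C1–H being flanked only by a CH2 and open to the amine, whereas the C4–H is crowded by the fully substituted C5, and from the neighbouring tertiary OH stabilising the negative charge that builds on O4. Chemoselectivity rests on singlet oxygen reacting far faster with a cisoid cyclic diene than with the isolated 1,2-disubstituted chain alkene. Acid-free solvent, low temperature and brief contact with base guard against aromatising dehydration of 15 and against beta-elimination of the C5 hydroxyl from 17.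

**Compound list**

1 | (E)-hex-3-en-1-ol | CC/C=C/CCO | starting material
2 | (E)-1-bromohex-3-ene | CC/C=C/CCBr | intermediate
3 | 11-bromoundec-1-ene | C=CCCCCCCCCCBr | starting material
4 | (E)-hex-3-enylmagnesium bromide | CC/C=C/CC[Mg]Br | intermediate
5 | (E)-heptadeca-1,14-diene | CC/C=C/CCCCCCCCCCCC=C | intermediate
6 | 4-iodophenol | Ic1ccc(O)cc1 | starting material
7 | 9-[(E)-heptadec-14-enyl]-9-borabicyclo[3.3.1]nonane | CC/C=C/CCCCCCCCCCCCCB1C2CCCC1CCC2 | intermediate
8 | 4-[(E)-heptadec-14-enyl]phenol | CC/C=C/CCCCCCCCCCCCCc1ccc(O)cc1 | intermediate
9 | 4-[(E)-heptadec-14-enyl]-4-hydroxycyclohexa-2,5-dien-1-one | CC/C=C/CCCCCCCCCCCCCC1(O)C=CC(=O)C=C1 | intermediate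
10 | (S)-4-[(E)-heptadec-14-enyl]-4-hydroxycyclohex-2-en-1-one | CC/C=C/CCCCCCCCCCCCC[C@]1(O)CCC(=O)C=C1 | intermediate
11 | (S)-4-[(E)-heptadec-14-enyl]-4-(triethylsilyloxy)cyclohex-2-en-1-one | CC/C=C/CCCCCCCCCCCCC[C@]1(O[Si](CC)(CC)CC)CCC(=O)C=C1 | intermediate
12 | lithium (S)-4-[(E)-heptadec-14-enyl]-4-(triethylsilyloxy)cyclohexa-1,5-dien-1-olate | CC/C=C/CCCCCCCCCCCCC[C@]1(O[Si](CC)(CC)CC)CC=C([O-])C=C1.[Li+] | intermediate
13 | (S)-4-[(E)-heptadec-14-enyl]-4-(triethylsilyloxy)cyclohexa-1,5-dien-1-yl trifluoromethanesulfonate | CC/C=C/CCCCCCCCCCCCC[C@]1(O[Si](CC)(CC)CC)CC=C(OS(=O)(=O)C(F)(F)F)C=C1 | intermediate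
14 | (S)-triethyl({1-[(E)-heptadec-14-enyl]cyclohexa-2,4-dien-1-yl}oxy)silane | CC/C=C/CCCCCCCCCCCCC[C@]1(O[Si](CC)(CC)CC)CC=CC=C1 | intermediate
15 | (S)-1-[(E)-heptadec-14-enyl]cyclohexa-2,4-dien-1-ol | CC/C=C/CCCCCCCCCCCCC[C@]1(O)CC=CC=C1 | intermediate
16 | (1R,4R,7S)-7-[(E)-heptadec-14-enyl]-2,3-dioxabicyclo[2.2.2]oct-5-en-7-ol (peroxide bridge syn to the OH) | CC/C=C/CCCCCCCCCCCCC[C@]1(O)C[C@@H]2C=C[C@H]1OO2 | intermediate
17 | (4R,5S)-5-[(E)-heptadec-14-enyl]-4,5-dihydroxycyclohex-2-en-1-one | CC/C=C/CCCCCCCCCCCCC[C@]1(O)CC(=O)C=C[C@H]1O | target

**Count**

Total step count: 10. Longest linear sequence: 10 steps (1 → 17); 3 and 6 enter as purchased materials.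

**Steps most likely to fail**

Step 5.
- Risk: the waxy quinol may not reach or fit the active site, so conversion may stall. The enzyme may discriminate poorly between the two enantiotopic alkenes or prefer the wrong one. Long incubation may also reduce the second alkene.
- Fallback: chemical instead of enzymatic desymmetrisation, setting out from 9 and rejoining the route at 11.
- 9 is silylated with Et3SiOTf and 2,6-lutidine to the prochiral 4-[(E)-heptadec-14-enyl]-4-(triethylsilyloxy)cyclohexa-2,5-dien-1-one F1.
- F1 is then submitted to copper hydride catalysed asymmetric conjugate reduction: Cu(OAc)2, a DTBM-SEGPHOS-type bisphosphine of the enantiomeric series that leads to the S product, polymethylhydrosiloxane, t-BuOH, toluene, low temperature.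
- This is a known way to desymmetrise 4,4-disubstituted cyclohexadienones, and it runs in homogeneous organic solution, where the lipid chain is no handicap. It delivers 11 directly, so step 6 is absorbed.

Step 10.
- Risk: oxygen may attack the chain-bearing face in part. The amine may remove the C4 bridgehead hydrogen. An ene reaction at C6–H may compete. The base may also push the product on to beta-elimination of the C5 hydroxyl.
- Fallback: the cycloaddition is kept, but the redox-neutral isomerisation is replaced by reductive opening and site-defined re-oxidation. It sets out from 16 and rejoins at 17.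
- The cold photooxygenation mixture holding 16 is treated with thiourea in MeOH instead of amine. This cleaves only the O–O bond and should give the all-cis (1S,2R,5R)-1-[(E)-heptadec-14-enyl]cyclohex-3-ene-1,2,5-triol F2.
- 2,2-Dimethoxypropane and pyridinium p-toluenesulfonate tie the vicinal cis-diol (O4 and O5) into the 4,5-O-isopropylidene alcohol F3. This leaves only the C1 hydroxyl free and should also help to separate material from the wrong face.
- MnO2 in CH2Cl2 oxidises the allylic alcohol to the 4,5-O-isopropylidene enone F4, and aqueous acetic acid releases 17.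

Step 9.
- Risk: aromatising dehydration of the free tertiary dienol during desilylation, work-up, chromatography or storage.

**Further compounds**

F1 | step 5 | 4-[(E)-heptadec-14-enyl]-4-(triethylsilyloxy)cyclohexa-2,5-dien-1-one | CC/C=C/CCCCCCCCCCCCCC1(O[Si](CC)(CC)CC)C=CC(=O)C=C1
F2 | step 10 | (1S,2R,5R)-1-[(E)-heptadec-14-enyl]cyclohex-3-ene-1,2,5-triol | CC/C=C/CCCCCCCCCCCCC[C@]1(O)C[C@@H](O)C=C[C@H]1O
F3 | step 10 | 4,5-O-isopropylidene alcohol (acetonide of F2 across the vicinal cis-diol, C1 hydroxyl free) | CC/C=C/CCCCCCCCCCCCC[C@]12C[C@@H](O)C=C[C@H]1OC(C)(C)O2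
F4 | step 10 | 4,5-O-isopropylidene enone (acetonide of 17) | CC/C=C/CCCCCCCCCCCCC[C@]12CC(=O)C=C[C@H]1OC(C)(C)O2
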